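The plan opens ring B between its acyl-bearing carbon and an adjacent C–OH carbon, which unfolds the central 2-acylphloroglucinol into a linear tetraketide ester. The key step, a magnesium-mediated Claisen cyclization, forges that single C–C bond and aromatizes ring B with its isovaleryl group already attached. It exploits the alternation in ring B of three C–OH carbons (former carbonyls C1, C3, C5) with three C-substituted carbons (C2 and C4 carrying the CH2 links to rings A and C, C6 carrying the acyl group). The precursor is a methyl 3,5,7-trioxodecanoate bearing both terminal rings, as benzyl ethers, on C2 and C4.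

Key step: step 9

Remark: chain carbons are numbered C1 (ester carbon) to C10 as in the decanoate. C2 and C4 are enolizable, so 9 and 11 are racemic and 13 and 17 are mixtures of epimers and keto–enol tautomers, drawn without configuration; the target has no stereocenter. Meldrum's acid, N-methoxy-N-methylacetamide and isovaleric acid are taken as purchased.

Step 1
Reactants: 1 2,4,6-trihydroxytoluene
Product: 3 2,4,6-trihydroxy-3-methylbenzaldehyde, via aryl iminium chloride 2 (not isolated)
Conditions: POCl3 (1.1 equiv), DMF, EtOAc, 0 °C to rt; then H2O, 60 °C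
Reagents that add atoms: N,N-dimethylformamide CN(C)C=O; water O
Why: Vilsmeier–Haack formylation: the two unsubstituted ring carbons of 1 are equivalent and strongly activated, so one equivalent of the chloroiminium reagent should give a single iminium salt that water hydrolyses to the aldehyde.

Step 2
Reactants: 3 2,4,6-trihydroxy-3-methylbenzaldehyde
Product: 4 2,6-dihydroxy-4-methoxy-3-methylbenzaldehyde
Conditions: Me2SO4 (1.0 equiv), K2CO3 (1.1 equiv), acetone, 0 °C to rt
Reagents that add atoms: dimethyl sulfate COS(=O)(=O)OC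
Why: Regioselective Williamson O-methylation: the hydroxyl para to the formyl group is the most acidic and the only one that cannot chelate the carbonyl oxygen, so a weak carbonate base with one equivalent of a hard methyl donor should etherify it in preference to the two ortho hydroxyls.

Step 3
Reactants: 4 2,6-dihydroxy-4-methoxy-3-methylbenzaldehyde
Product: 5 2,6-bis(benzyloxy)-4-methoxy-3-methylbenzaldehyde
Conditions: BnBr (2.5 equiv), K2CO3 (3 equiv), DMF, 60 °C
Reagents that add atoms: benzyl bromide BrCc1ccccc1
Why: Williamson etherification: with excess BnBr and K2CO3 in warm DMF both carbonyl-flanking phenols should be benzylated at oxygen, giving ethers that survive enolates, methoxide and trifluoroacetic acid and leave by hydrogenolysis at the end.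

Step 4
Reactants: 5 2,6-bis(benzyloxy)-4-methoxy-3-methylbenzaldehyde; 6 Meldrum's acid (2,2-dimethyl-1,3-dioxane-4,6-dione)
Product: 10 methyl 3-[2,6-bis(benzyloxy)-4-methoxy-3-methylphenyl]propanoate, via arylidene Meldrum's acid 7 (not isolated), via arylmethyl Meldrum's acid 8 (not isolated), via malonic half ester 9 (not isolated)
Conditions: Hantzsch ester (diethyl 2,6-dimethyl-1,4-dihydropyridine-3,5-dicarboxylate, 1.1 equiv), L-proline (20 mol %), MeOH, rt; concentrate; then pyridine/MeOH (10:1), Cu powder (cat.), reflux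
Reagents that add atoms: methanol CO
Why: Tandem Knoevenagel condensation and Hantzsch ester transfer hydrogenation (organocatalytic reductive alkylation) of Meldrum's acid, which condenses even with hindered electron-rich aldehydes, followed by methanolysis of the dioxanedione and decarboxylation of the malonic half ester in hot pyridine, should give the propanoate without any 2,4,6-trioxygenated benzyl halide, a species prone to ionize and self-alkylate.

Step 5
Reactants: 10 methyl 3-[2,6-bis(benzyloxy)-4-methoxy-3-methylphenyl]propanoate (two molecules)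
Product: 11 methyl 2-[2,6-bis(benzyloxy)-4-methoxy-3-methylbenzyl]-5-[2,6-bis(benzyloxy)-4-methoxy-3-methylphenyl]-3-oxopentanoate (racemic)
Conditions: NaH (0.6 equiv per ester), MeOH (cat.), THF, reflux; then AcOH, 0 °C
Reagents that add atoms: none
Why: Claisen self-condensation: two molecules of 10 join to the β-keto ester, which is drawn out of the equilibrium as its sodium enolate, and the dimer already carries one arylmethyl group on C2 and the second as the branch on the C4 methylene, so both terminal rings are in place (C2 is set without control).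

Step 6
Reactants: 11 methyl 2-[2,6-bis(benzyloxy)-4-methoxy-3-methylbenzyl]-5-[2,6-bis(benzyloxy)-4-methoxy-3-methylphenyl]-3-oxopentanoate; 12 N-methoxy-N-methylacetamide
Product: 13 methyl 2,4-bis[2,6-bis(benzyloxy)-4-methoxy-3-methylbenzyl]-3,5-dioxohexanoate
Conditions: LiN(i-Pr)2 (2.3 equiv), THF, −78 to 0 °C; 12 (1.3 equiv), −78 to 0 °C; AcOH
Reagents that add atoms: none
Why: Acylation of a β-keto ester dianion (Huckin–Weiler type) with a Weinreb amide: the second deprotonation makes C4 the most nucleophilic carbon, and the chelated tetrahedral adduct releases the methyl ketone only on quench, which prevents over-addition.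

Step 7
Reactants: 14 isovaleric acid (3-methylbutanoic acid)
Product: 16 N-methoxy-N,3-dimethylbutanamide, via acyl imidazole 15 (not isolated)
Conditions: CDI (1.1 equiv), CH2Cl2, rt; then MeNH(OMe)·HCl (1.2 equiv), rt
Reagents that add atoms: N,O-dimethylhydroxylamine hydrochloride CNOC.Cl
Why: Weinreb amide synthesis through the acyl imidazole: CDI activates the acid under neutral conditions and N,O-dimethylhydroxylamine then displaces imidazole.

Step 8
Reactants: 13 methyl 2,4-bis[2,6-bis(benzyloxy)-4-methoxy-3-methylbenzyl]-3,5-dioxohexanoate; 16 N-methoxy-N,3-dimethylbutanamide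
Product: 17 methyl 2,4-bis[2,6-bis(benzyloxy)-4-methoxy-3-methylbenzyl]-9-methyl-3,5,7-trioxodecanoate
Conditions: LiN(i-Pr)2 (3.5 equiv), THF, −78 to 0 °C; 16 (1.3 equiv), −78 to −20 °C; AcOH, −78 °C
Reagents that add atoms: none
Why: Harris-type acylation of a polyanion: after C2-H and C4-H the third equivalent of base removes a proton of the C6 methyl group, and this terminal, least stabilized carbanion should attack the Weinreb amide to give the 5,7-diketone directly, so that no ketone mask and no acidic unmasking (a risk of pyranone formation) is needed.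

Step 9
Reactants: 17 methyl 2,4-bis[2,6-bis(benzyloxy)-4-methoxy-3-methylbenzyl]-9-methyl-3,5,7-trioxodecanoate
Product: 18 1-{3,5-bis[2,6-bis(benzyloxy)-4-methoxy-3-methylbenzyl]-2,4,6-trihydroxyphenyl}-3-methylbutan-1-one
Conditions: Mg(OMe)2 (5 equiv), MeOH/THF (3:1), rt to reflux, Ar; then 1 M HCl, 0 °C
Reagents that add atoms: none
Why: Mg(OMe)2 deprotonates the C5/C7 diketone and holds the tricarbonyl chain as a magnesium chelate in which nucleophilic C6 lies close to the ester carbon C1; C6 adds to C1, methoxide leaves, and the resulting 2-acylcyclohexane-1,3,5-trione enolizes at C2, C4 and C6 to the aromatic 2-acylphloroglucinol, which acts as the thermodynamic sink. The closest known reaction type is the Claisen (Dieckmann-type) cyclization of 3,5,7-trioxo esters to acylphloroglucinols, the laboratory counterpart of polyketide synthase folding. Ring B closes by a 6-(enolendo)-exo-trig attack of the diketone enolate on the ester carbonyl. No stereocenter is formed, and all C2/C4 epimers and tautomers of 17 converge because both centres become aromatic carbons. The step needs the Claisen mode to beat aldol closure (C2 on C7) and lactonization (oxygen on C5 to C1): the arylmethyl group on C2 leaves the aldol adduct unable to aromatize, so it is expected to revert, and Mg(OMe)2 in methanol reopens a 4-hydroxy-2-pyranone to the open ester, which should leave the aromatic Claisen product as the only irreversible outlet. The benzyl ethers on rings A and C are inert to methoxide and leave no free phenol through which a methylene bridge could be exchanged.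

Step 10
Reactants: 18 1-{3,5-bis[2,6-bis(benzyloxy)-4-methoxy-3-methylbenzyl]-2,4,6-trihydroxyphenyl}-3-methylbutan-1-one
Product: 19 2,4-bis[2,6-bis(benzyloxy)-4-methoxy-3-methylbenzyl]-6-(3-methylbutanoyl)benzene-1,3,5-triyl triacetate
Conditions: Ac2O (6 equiv), pyridine, DMAP (cat.), CH2Cl2, rt
Reagents that add atoms: acetic anhydride CC(=O)OC(C)=O
Why: DMAP-catalysed O-acetylation: the hard acyl donor reacts at the three phenolic oxygens of ring B, and the triacetate is no longer electron-rich enough for ipso-protonation and loss of a trioxygenated benzyl cation in the acidic acylation that follows.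

Step 11
Reactants: 19 2,4-bis[2,6-bis(benzyloxy)-4-methoxy-3-methylbenzyl]-6-(3-methylbutanoyl)benzene-1,3,5-triyl triacetate; 14 isovaleric acid (4 equiv)
Product: 20 2,4-bis[2,6-bis(benzyloxy)-4-methoxy-3-methyl-5-(3-methylbutanoyl)benzyl]-6-(3-methylbutanoyl)benzene-1,3,5-triyl triacetate
Conditions: TFAA (5 equiv), CH2Cl2, 0 °C to rt
Reagents that add atoms: none
Why: Friedel–Crafts acylation with the mixed anhydride formed from isovaleric acid and TFAA: each terminal ring has exactly one unsubstituted carbon, flanked by OBn and OMe and para to the second OBn, so the acyl group can enter only at the required position, while the fully substituted and deactivated ring B stays untouched.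

Step 12
Reactants: 20 2,4-bis[2,6-bis(benzyloxy)-4-methoxy-3-methyl-5-(3-methylbutanoyl)benzyl]-6-(3-methylbutanoyl)benzene-1,3,5-triyl triacetate
Product: 22 1-{3,5-bis[2,6-dihydroxy-4-methoxy-3-methyl-5-(3-methylbutanoyl)benzyl]-2,4,6-trihydroxyphenyl}-3-methylbutan-1-one (target), via triphenol tetrabenzyl ether 21 (not isolated)
Conditions: K2CO3 (3.5 equiv), MeOH/THF, rt; AcOH; then H2 (1 atm), 10% Pd/C, EtOAc, rt
Reagents that add atoms: none
Why: Methanolysis of the three aryl acetates (transesterification) followed, after neutralization, by hydrogenolysis of the four benzyl ethers on Pd/C: the basic stage is run while rings A and C are still ethers, which rules out base-induced exchange of the methylene bridges, the last operation is neutral, and the aryl ketones, vinylogous esters of trioxygenated rings, should resist reduction.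

Compound list
1 | 2,4,6-trihydroxytoluene | Cc1c(O)cc(O)cc1O | starting material
2 | N-[(2,4,6-trihydroxy-3-methylphenyl)methylidene]-N-methylmethanaminium chloride | C[N+](C)=Cc1c(O)cc(O)c(C)c1O.[Cl-] | intermediate
3 | 2,4,6-trihydroxy-3-methylbenzaldehyde | Cc1c(O)cc(O)c(C=O)c1O | intermediate
4 | 2,6-dihydroxy-4-methoxy-3-methylbenzaldehyde | COc1cc(O)c(C=O)c(O)c1C | intermediate
5 | 2,6-bis(benzyloxy)-4-methoxy-3-methylbenzaldehyde | COc1cc(OCc2ccccc2)c(C=O)c(OCc2ccccc2)c1C | intermediate
6 | Meldrum's acid (2,2-dimethyl-1,3-dioxane-4,6-dione) | CC1(C)OC(=O)CC(=O)O1 | starting material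
7 | 5-[2,6-bis(benzyloxy)-4-methoxy-3-methylbenzylidene]-2,2-dimethyl-1,3-dioxane-4,6-dione | CC1(C)OC(=O)C(=Cc2c(OCc3ccccc3)cc(OC)c(C)c2OCc2ccccc2)C(=O)O1 | intermediate
8 | 5-[2,6-bis(benzyloxy)-4-methoxy-3-methylbenzyl]-2,2-dimethyl-1,3-dioxane-4,6-dione | CC1(C)OC(=O)C(Cc2c(OCc3ccccc3)cc(OC)c(C)c2OCc2ccccc2)C(=O)O1 | intermediate
9 | 2-[2,6-bis(benzyloxy)-4-methoxy-3-methylbenzyl]-3-methoxy-3-oxopropanoic acid (racemic) | COC(=O)C(Cc1c(OCc2ccccc2)cc(OC)c(C)c1OCc1ccccc1)C(O)=O | intermediate
10 | methyl 3-[2,6-bis(benzyloxy)-4-methoxy-3-methylphenyl]propanoate | COC(=O)CCc1c(OCc2ccccc2)cc(OC)c(C)c1OCc1ccccc1 | intermediate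
11 | methyl 2-[2,6-bis(benzyloxy)-4-methoxy-3-methylbenzyl]-5-[2,6-bis(benzyloxy)-4-methoxy-3-methylphenyl]-3-oxopentanoate (racemic) | COC(=O)C(Cc1c(OCc2ccccc2)cc(OC)c(C)c1OCc1ccccc1)C(=O)CCc1c(OCc2ccccc2)cc(OC)c(C)c1OCc1ccccc1 | intermediate
12 | N-methoxy-N-methylacetamide | CON(C)C(C)=O | starting material
13 | methyl 2,4-bis[2,6-bis(benzyloxy)-4-methoxy-3-methylbenzyl]-3,5-dioxohexanoate (epimer and tautomer mixture) | COC(=O)C(Cc1c(OCc2ccccc2)cc(OC)c(C)c1OCc1ccccc1)C(=O)C(Cc1c(OCc2ccccc2)cc(OC)c(C)c1OCc1ccccc1)C(C)=O | intermediate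
14 | isovaleric acid (3-methylbutanoic acid) | CC(C)CC(O)=O | starting material
15 | 1-(1H-imidazol-1-yl)-3-methylbutan-1-one | CC(C)CC(=O)n1ccnc1 | intermediate
16 | N-methoxy-N,3-dimethylbutanamide | CON(C)C(=O)CC(C)C | intermediate
17 | methyl 2,4-bis[2,6-bis(benzyloxy)-4-methoxy-3-methylbenzyl]-9-methyl-3,5,7-trioxodecanoate (epimer and tautomer mixture) | COC(=O)C(Cc1c(OCc2ccccc2)cc(OC)c(C)c1OCc1ccccc1)C(=O)C(Cc1c(OCc2ccccc2)cc(OC)c(C)c1OCc1ccccc1)C(=O)CC(=O)CC(C)C | intermediate
18 | 1-{3,5-bis[2,6-bis(benzyloxy)-4-methoxy-3-methylbenzyl]-2,4,6-trihydroxyphenyl}-3-methylbutan-1-one | COc1cc(OCc2ccccc2)c(Cc2c(O)c(Cc3c(OCc4ccccc4)cc(OC)c(C)c3OCc3ccccc3)c(O)c(C(=O)CC(C)C)c2O)c(OCc2ccccc2)c1C | intermediate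
19 | 2,4-bis[2,6-bis(benzyloxy)-4-methoxy-3-methylbenzyl]-6-(3-methylbutanoyl)benzene-1,3,5-triyl triacetate | COc1cc(OCc2ccccc2)c(Cc2c(OC(C)=O)c(Cc3c(OCc4ccccc4)cc(OC)c(C)c3OCc3ccccc3)c(OC(C)=O)c(C(=O)CC(C)C)c2OC(C)=O)c(OCc2ccccc2)c1C | intermediate
20 | 2,4-bis[2,6-bis(benzyloxy)-4-methoxy-3-methyl-5-(3-methylbutanoyl)benzyl]-6-(3-methylbutanoyl)benzene-1,3,5-triyl triacetate | COc1c(C(=O)CC(C)C)c(OCc2ccccc2)c(Cc2c(OC(C)=O)c(Cc3c(OCc4ccccc4)c(C(=O)CC(C)C)c(OC)c(C)c3OCc3ccccc3)c(OC(C)=O)c(C(=O)CC(C)C)c2OC(C)=O)c(OCc2ccccc2)c1C | intermediate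
21 | 1-{3,5-bis[2,6-bis(benzyloxy)-4-methoxy-3-methyl-5-(3-methylbutanoyl)benzyl]-2,4,6-trihydroxyphenyl}-3-methylbutan-1-one | COc1c(C(=O)CC(C)C)c(OCc2ccccc2)c(Cc2c(O)c(Cc3c(OCc4ccccc4)c(C(=O)CC(C)C)c(OC)c(C)c3OCc3ccccc3)c(O)c(C(=O)CC(C)C)c2O)c(OCc2ccccc2)c1C | intermediate
22 | 1-{3,5-bis[2,6-dihydroxy-4-methoxy-3-methyl-5-(3-methylbutanoyl)benzyl]-2,4,6-trihydroxyphenyl}-3-methylbutan-1-one | COc1c(C)c(O)c(Cc2c(O)c(Cc3c(O)c(C)c(OC)c(C(=O)CC(C)C)c3O)c(O)c(C(=O)CC(C)C)c2O)c(O)c1C(=O)CC(C)C | target

Total step count: 12. Longest linear sequence: 11 steps (steps 1 to 6 and 8 to 12); step 7 is a one-step side branch.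

Steps most likely to fail

Step 9 (closure of ring B). The chain may fold in a non-productive mode, or methoxide may cut it by retro-Claisen attack at the crowded C3 or C5 ketone before the hindered ester carbonyl is reached. The fallback sets out from 5 and 14 and returns at 18. Aldehyde 5 would be reduced (NaBH4, MeOH/THF, 0 °C) to [2,6-bis(benzyloxy)-4-methoxy-3-methylphenyl]methanol F1. Phloroglucinol and 14 (BF3·OEt2, 80 °C, Friedel–Crafts acylation) would give 1-(2,4,6-trihydroxyphenyl)-3-methylbutan-1-one F2. F2 and F1 (2.1 equiv, added slowly) in (CF3)2CHOH at rt would then undergo a twofold Friedel–Crafts benzylation at the two free ring carbons of F2 to give 18. This gives up the folding logic and accepts a bridging reaction on a free phloroglucinol, with self-condensation of F1 as its own hazard.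

Step 8 (trianion acylation). Deprotonation may stop at the dianion, or proton transfer from the amide may outrun C-acylation, so that 13 is returned. The fallback sets out from 11 and returns at 17. Purchased ethyl 5-methyl-3-oxohexanoate would be ketalized (ethylene glycol, TsOH, toluene, Dean–Stark) to ethyl [2-(2-methylpropyl)-1,3-dioxolan-2-yl]acetate F3 and converted (MeNH(OMe)·HCl, i-PrMgCl, THF, −20 °C) into N-methoxy-N-methyl-2-[2-(2-methylpropyl)-1,3-dioxolan-2-yl]acetamide F4. The dianion of 11 (LiN(i-Pr)2, 2.3 equiv, THF) would be acylated with F4 to the C7 ketal of 17, methyl 2,4-bis[2,6-bis(benzyloxy)-4-methoxy-3-methylbenzyl]-6-[2-(2-methylpropyl)-1,3-dioxolan-2-yl]-3,5-dioxohexanoate F5. Brief hydrolysis (1 M HCl, THF, rt) would release 17. Only dianion chemistry is then required, at the price of one acidic step.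

Step 2 (mono-methylation). Alkylation may spread to a hydroxyl next to the formyl group or go on to a dimethyl ether, which would erode the supply of 4. The fallback sets out from 3 and returns at 4. Exhaustive methylation (Me2SO4 in excess, K2CO3, acetone, reflux) would give 2,4,6-trimethoxy-3-methylbenzaldehyde F6. AlCl3 (excess, CH2Cl2, rt) would then cleave the two methyl ethers that flank the formyl group by way of aluminium chelates, leaving the para ether and giving 4.

Further compounds
F1 | step 9 | [2,6-bis(benzyloxy)-4-methoxy-3-methylphenyl]methanol | COc1cc(OCc2ccccc2)c(CO)c(OCc2ccccc2)c1C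
F2 | step 9 | 1-(2,4,6-trihydroxyphenyl)-3-methylbutan-1-one | CC(C)CC(=O)c1c(O)cc(O)cc1O
F3 | step 8 | ethyl [2-(2-methylpropyl)-1,3-dioxolan-2-yl]acetate | CCOC(=O)CC1(CC(C)C)OCCO1
F4 | step 8 | N-methoxy-N-methyl-2-[2-(2-methylpropyl)-1,3-dioxolan-2-yl]acetamide | CON(C)C(=O)CC1(CC(C)C)OCCO1
F5 | step 8 | methyl 2,4-bis[2,6-bis(benzyloxy)-4-methoxy-3-methylbenzyl]-6-[2-(2-methylpropyl)-1,3-dioxolan-2-yl]-3,5-dioxohexanoate | COC(=O)C(Cc1c(OCc2ccccc2)cc(OC)c(C)c1OCc1ccccc1)C(=O)C(Cc1c(OCc2ccccc2)cc(OC)c(C)c1OCc1ccccc1)C(=O)CC1(CC(C)C)OCCO1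
F6 | step 2 | 2,4,6-trimethoxy-3-methylbenzaldehyde | COc1cc(OC)c(C=O)c(OC)c1C
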